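Numbering: germacrane (ring C1–C10; C11, C12, C13 on C7; C14 on C10; C15 on C4). Bonds cut, in retrosynthetic order: the C15–O acyl bond; O–C8 together with C11–C12 (the C12(=O)–O unit leaves as CO2); ring bond C7–C8; C6–C7; C3–C4; C1–C2.
Feature used: on the ten-membered ring, the exocyclic sp2 carbon C11 and ring carbon C8 are 1,3-related through C7. A C11 nucleophile (C–B, then C–Cu) and a C8 electrophile (C–Br) therefore match the electrophilic carbon and the subsequently nucleophilic oxygen of CO2, closing the five-membered ring O–C8–C7–C11–C12.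
Forward: a linear C14 chain is joined (C1–C2, C3–C4, C6–C7). The carbocycle closes at C7–C8 by a 2-bromoallylchromium–aldehyde addition, the lactone ring is then made from CO2, and the side-chain ester is attached last.
Stereochemistry: C6 is set by catalytic asymmetric alkynylation, and C7 and C8 are relayed from C6 in the ring closure. C8 is then inverted twice (OH to Br, Br to O), each time stereospecifically, which ends in the trans-8,12-olide.
Alkenes: C1=C10 by syn-methylalumination, C4=C5 by syn-carbocupration, side chain by syn-hydrostannation.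

Key step: step 16

Assumption: (S,S)-ProPhenol is taken to deliver the alkynylzinc to the Si face of enal 11; if the sense is the opposite one, the equally available (R,R)-ligand is used. Compounds 1, 4, 12 and 28 are catalogue chemicals.

Step 1
Reactants: 1 4-methoxybenzyl propargyl ether
Product: 3 methyl 4-[(4-methoxybenzyl)oxy]but-2-ynoate, via lithium acetylide 2 (not isolated)
Conditions: n-BuLi, THF, −78 °C; ClCO2Me, −78 °C to 0 °C
Reagents that add atoms: methyl chloroformate, COC(=O)Cl
Why: Deprotonation of a terminal alkyne and C-acylation of the lithium acetylide with a chloroformate is the standard entry to 4-alkoxybut-2-ynoates, and the PMB ether is inert.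

Step 2
Reactants: 4 4-(tert-butyldimethylsilyloxy)but-1-yne
Product: 6 (E)-6-(tert-butyldimethylsilyloxy)-4-methylhex-3-en-1-ol, via alkenyldimethylalane 5 (not isolated)
Conditions: Me3Al, Cp2ZrCl2 (20 mol %), CH2Cl2, 0 °C to rt; volatiles removed; n-BuLi, THF–hexane, −78 to 0 °C; ethylene oxide, −78 °C to rt
Reagents that add atoms: trimethylaluminium, C[Al](C)C; ethylene oxide, C1CO1
Why: Negishi Zr-catalysed syn-methylalumination puts CH3 on C10 and Al on C1 (E-alkene fixed), and the derived lithium alanate opens oxirane with retention of geometry (alkenylalanate–epoxide alkylation), which adds C2 and C3.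

Step 3
Reactants: 6 (E)-6-(tert-butyldimethylsilyloxy)-4-methylhex-3-en-1-ol
Product: 7 (E)-6-bromo-3-methylhex-3-enyl tert-butyldimethylsilyl ether
Conditions: CBr4, PPh3, CH2Cl2, 0 °C
Reagents that add atoms: carbon tetrabromide, BrC(Br)(Br)Br
Why: Appel bromination of a primary alcohol is neutral and leaves the silyl ether and the trisubstituted alkene untouched.

Step 4
Reactants: 7 (E)-6-bromo-3-methylhex-3-enyl tert-butyldimethylsilyl ether; 3 methyl 4-[(4-methoxybenzyl)oxy]but-2-ynoate
Product: 9 methyl (2Z,6E)-9-(tert-butyldimethylsilyloxy)-3-[(4-methoxybenzyloxy)methyl]-7-methylnona-2,6-dienoate, via Grignard reagent 8 (not isolated)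
Conditions: Mg, THF, rt; CuBr·SMe2, THF, −45 °C; 3, −78 °C; sat. aq NH4Cl at −78 °C
Reagents that add atoms: none
Why: Syn-carbocupration of an ynoate by an alkylcopper, with protonation of the alkenylcopper at −78 °C, puts C3 and H5 cis, so that C15 is cis to C6 and C3 is trans to C6 as in the target.

Step 5
Reactants: 9 methyl (2Z,6E)-9-(tert-butyldimethylsilyloxy)-3-[(4-methoxybenzyloxy)methyl]-7-methylnona-2,6-dienoate
Product: 10 (2Z,6E)-9-(tert-butyldimethylsilyloxy)-3-[(4-methoxybenzyloxy)methyl]-7-methylnona-2,6-dien-1-ol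
Conditions: DIBAL-H (2.2 equiv), CH2Cl2, −78 °C; Rochelle salt
Reagents that add atoms: none
Why: DIBAL-H reduces enoates cleanly in the 1,2-sense to allylic alcohols without touching silyl or benzyl-type ethers or the alkene geometry.

Step 6
Reactants: 10 (2Z,6E)-9-(tert-butyldimethylsilyloxy)-3-[(4-methoxybenzyloxy)methyl]-7-methylnona-2,6-dien-1-ol
Product: 11 (2Z,6E)-9-(tert-butyldimethylsilyloxy)-3-[(4-methoxybenzyloxy)methyl]-7-methylnona-2,6-dienal
Conditions: MnO2, CH2Cl2, rt
Reagents that add atoms: none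
Why: Neutral MnO2 oxidation is selective for the allylic alcohol and should keep the geometry of the β,β-disubstituted enal.

Step 7
Reactants: 11 (2Z,6E)-9-(tert-butyldimethylsilyloxy)-3-[(4-methoxybenzyloxy)methyl]-7-methylnona-2,6-dienal; 12 tert-butyldimethyl(prop-2-yn-1-yloxy)silane
Product: 14 (4R,5Z,9E)-1,12-bis(tert-butyldimethylsilyloxy)-6-[(4-methoxybenzyloxy)methyl]-10-methyldodeca-5,9-dien-2-yn-4-ol, via methylzinc acetylide 13 (not isolated)
Conditions: 12 (3 equiv), Me2Zn (3 equiv), (S,S)-ProPhenol (10 mol %), Ph3PO (20 mol %), toluene, 4 °C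
Reagents that add atoms: none
Why: The dinuclear Zn–ProPhenol asymmetric alkynylation works well with α,β-unsaturated aldehydes; it forms C6–C7 and sets C6 (R, 6α-oxygen) by catalyst control through Si-face delivery.

Step 8
Reactants: 14 (4R,5Z,9E)-1,12-bis(tert-butyldimethylsilyloxy)-6-[(4-methoxybenzyloxy)methyl]-10-methyldodeca-5,9-dien-2-yn-4-ol
Product: 16 (2Z,4R,5Z,9E)-2-bromo-1,12-bis(tert-butyldimethylsilyloxy)-6-[(4-methoxybenzyloxy)methyl]-10-methyldodeca-2,5,9-trien-4-ol, via cyclic sodium alanate 15 (not isolated)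
Conditions: Red-Al, THF, 0 °C to rt; then NBS, −78 °C
Reagents that add atoms: N-bromosuccinimide, O=C1CCC(=O)N1Br
Why: Hydroxyl-directed trans-hydroalumination of a propargylic alcohol delivers H to C7 and Al to C11 in a five-membered alanate, and bromodealumination with retention gives the C11 bromide, kept cold so that loss of the C13 silyloxide to an allene stays slow.

Step 9
Reactants: 16 (2Z,4R,5Z,9E)-2-bromo-1,12-bis(tert-butyldimethylsilyloxy)-6-[(4-methoxybenzyloxy)methyl]-10-methyldodeca-2,5,9-trien-4-ol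
Product: 17 (2Z,4R,5Z,9E)-2-bromo-1,4,12-tris(tert-butyldimethylsilyloxy)-6-[(4-methoxybenzyloxy)methyl]-10-methyldodeca-2,5,9-triene
Conditions: TBSOTf, 2,6-lutidine, CH2Cl2, −78 to 0 °C
Reagents that add atoms: tert-butyldimethylsilyl triflate, CC(C)(C)[Si](C)(C)OS(=O)(=O)C(F)(F)F
Why: Silyl triflate with a hindered base silylates the secondary bis-allylic alcohol without ionising it, and O6 then stays masked until the last step.

Step 10
Reactants: 17 (2Z,4R,5Z,9E)-2-bromo-1,4,12-tris(tert-butyldimethylsilyloxy)-6-[(4-methoxybenzyloxy)methyl]-10-methyldodeca-2,5,9-triene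
Product: 18 (2Z,4R,5Z,9E)-2-bromo-4-(tert-butyldimethylsilyloxy)-6-[(4-methoxybenzyloxy)methyl]-10-methyldodeca-2,5,9-triene-1,12-diol
Conditions: HF·pyridine, pyridine, THF, 0 °C
Reagents that add atoms: none
Why: Buffered HF·pyridine cleaves primary TBS ethers much faster than a hindered secondary one, so O8 and O13 are freed together while O6 stays silylated and the medium is too weakly acidic to ionise C6.

Step 11
Reactants: 18 (2Z,4R,5Z,9E)-2-bromo-4-(tert-butyldimethylsilyloxy)-6-[(4-methoxybenzyloxy)methyl]-10-methyldodeca-2,5,9-triene-1,12-diol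
Product: 19 (3E,7Z,9R,10Z)-11,12-dibromo-9-(tert-butyldimethylsilyloxy)-7-[(4-methoxybenzyloxy)methyl]-3-methyldodeca-3,7,10-trien-1-ol
Conditions: NBS, Me2S, CH2Cl2, −30 to 0 °C
Reagents that add atoms: N-bromosuccinimide, O=C1CCC(=O)N1Br
Why: In the Corey–Kim halogenation only the allylic alkoxysulfonium ion is displaced by bromide, whereas that of the saturated primary alcohol reverts to the alcohol on work-up, and trisubstituted alkenes are tolerated.

Step 12
Reactants: 19 (3E,7Z,9R,10Z)-11,12-dibromo-9-(tert-butyldimethylsilyloxy)-7-[(4-methoxybenzyloxy)methyl]-3-methyldodeca-3,7,10-trien-1-ol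
Product: 20 (3E,7Z,9R,10Z)-11,12-dibromo-9-(tert-butyldimethylsilyloxy)-7-[(4-methoxybenzyloxy)methyl]-3-methyldodeca-3,7,10-trienal
Conditions: Dess–Martin periodinane, NaHCO3, CH2Cl2, 0 °C
Reagents that add atoms: none
Why: Buffered Dess–Martin oxidation gives β,γ-unsaturated aldehydes without moving the double bond into conjugation, and it tolerates allylic bromides; the aldehyde is used at once.

Step 13
Reactants: 20 (3E,7Z,9R,10Z)-11,12-dibromo-9-(tert-butyldimethylsilyloxy)-7-[(4-methoxybenzyloxy)methyl]-3-methyldodeca-3,7,10-trienal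
Product: 22 (6R,7R,8S)-11-bromo-6-(tert-butyldimethylsilyloxy)-15-(4-methoxybenzyloxy)-12-norgermacra-1(10)E,4Z,11(13)-trien-8-ol (6α-OTBS, 7α-H, 8α-OH), via allylchromium dichloride 21 (not isolated)
Conditions: CrCl2 (nickel-free, excess), THF, rt, slow addition of 20 (final 2 mM)
Reagents that add atoms: none
Why: Nozaki–Hiyama allylation in its 2-haloallyl form: without nickel, Cr(II) inserts only into the allylic C–Br bond, and the (E)-allylchromium adds through a chair transition state with C6 and C9 equatorial, which should give the 7,8-anti (8α-OH) relation; attack on the alkene face anti to OTBS in the A(1,3)-minimised rotamer (H6 eclipsing C11–Br) relays C6 to C7, and closure of germacrane-type ten-membered rings by allylmetal–aldehyde addition is well precedented.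

Step 14
Reactants: 22 (6R,7R,8S)-11-bromo-6-(tert-butyldimethylsilyloxy)-15-(4-methoxybenzyloxy)-12-norgermacra-1(10)E,4Z,11(13)-trien-8-ol
Product: 23 (6R,7R,8S)-6-(tert-butyldimethylsilyloxy)-15-(4-methoxybenzyloxy)-11-(4,4,5,5-tetramethyl-1,3,2-dioxaborolan-2-yl)-12-norgermacra-1(10)E,4Z,11(13)-trien-8-ol
Conditions: B2pin2, PdCl2(PPh3)2 (3 mol %), PPh3, KOPh, toluene, 50 °C
Reagents that add atoms: bis(pinacolato)diboron, CC1(C)OB(OC1(C)C)B1OC(C)(C)C(C)(C)O1
Why: Miyaura borylation of 1-alkenyl bromides under phenoxide activation runs at 50 °C, tolerates free alcohols and allylic ethers, and is mild enough for the 1,5-diene (no Cope rearrangement).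

Step 15
Reactants: 23 (6R,7R,8S)-6-(tert-butyldimethylsilyloxy)-15-(4-methoxybenzyloxy)-11-(4,4,5,5-tetramethyl-1,3,2-dioxaborolan-2-yl)-12-norgermacra-1(10)E,4Z,11(13)-trien-8-ol
Product: 24 (6R,7S,8R)-8-bromo-6-(tert-butyldimethylsilyloxy)-15-(4-methoxybenzyloxy)-11-(4,4,5,5-tetramethyl-1,3,2-dioxaborolan-2-yl)-12-norgermacra-1(10)E,4Z,11(13)-triene (8β-Br)
Conditions: CBr4, PPh3, CH2Cl2, 0 °C to rt
Reagents that add atoms: carbon tetrabromide, BrC(Br)(Br)Br
Why: In the Appel reaction the alkoxyphosphonium salt of the secondary 8α-alcohol is displaced by bromide with inversion (SN2) under neutral conditions that leave the alkenylboronate, the silyl and PMB ethers and the diene untouched, which gives the 8β-bromide.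

Step 16
Reactants: 24 (6R,7S,8R)-8-bromo-6-(tert-butyldimethylsilyloxy)-15-(4-methoxybenzyloxy)-11-(4,4,5,5-tetramethyl-1,3,2-dioxaborolan-2-yl)-12-norgermacra-1(10)E,4Z,11(13)-triene
Product: 26 (6R,7R,8S)-6-(tert-butyldimethylsilyloxy)-15-(4-methoxybenzyloxy)germacra-1(10)E,4Z,11(13)-trien-12,8-olide (trans-fused, 8α-O), via potassium carboxylate 25 (not isolated)
Conditions: CO2 (1 atm), (IPr)CuCl (10 mol %), KOt-Bu (1.1 equiv), 18-crown-6 (cat.), THF, 60 °C
Reagents that add atoms: carbon dioxide, O=C=O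
Why: Proposed new method: (IPr)CuOt-Bu, formed from the chloride and KOt-Bu, takes the 1-substituted vinyl group of 24 over from boron, CO2 inserts into the Cu–C11 bond (C11–C12), and alkoxide exchange releases potassium acrylate 25, whose carboxylate oxygen displaces the C8 bromide (O–C8), so that CO2 is stitched in as C12(=O)–O in one flask. The closest known reaction types are the NHC–copper(I)-catalysed carboxylation of alkenylboronic esters with CO2 and the invertive lactonisation of alkali carboxylates onto secondary halides or sulfonates; their merger on a γ-halo alkenylboronate has not been shown. The only ring closed is the γ-lactone (O, C8, C7, C11, C12), by a 5-exo-tet SN2 for which the flexible ten-membered ring can place C7–C11 antiperiplanar to C8–Br. C8 is the only stereocentre touched and is set stereospecifically: backside attack turns the 8β-bromide into the 8α-oxygen and hence the trans ring fusion, while C6 and C7 are spectators. The step needs site selectivity (8,12- and not 6,12-olide), secured because only C8 carries a leaving group and O6 is silylated; it also needs carboxylation to outrun E2 or 1,3-elimination, secured because under CO2 free tert-butoxide is buffered as its carbonate, the boron-bearing carbon is sp2 (closure to a methylenecyclopropane is strained and badly aligned), and the carboxylate is a weak base held next to C8.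

Step 17
Reactants: 26 (6R,7R,8S)-6-(tert-butyldimethylsilyloxy)-15-(4-methoxybenzyloxy)germacra-1(10)E,4Z,11(13)-trien-12,8-olide
Product: 27 (6R,7R,8S)-6-(tert-butyldimethylsilyloxy)-15-hydroxygermacra-1(10)E,4Z,11(13)-trien-12,8-olide
Conditions: DDQ, CH2Cl2–pH 7 buffer, 0 °C
Reagents that add atoms: none
Why: Oxidative PMB cleavage with buffered DDQ is orthogonal to the TBS ether and to the α-methylene lactone and avoids the acid that would trigger transannular cyclisation of the 1,5-diene.

Step 18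
Reactants: 28 but-2-yn-1-ol
Product: 29 (E)-2-(tributylstannyl)but-2-en-1-ol
Conditions: Bu3SnH, PdCl2(PPh3)2 (2 mol %), THF, 0 °C to rt
Reagents that add atoms: tributyltin hydride, CCCC[SnH](CCCC)CCCC
Why: Pd-catalysed syn-hydrostannation of a propargylic alcohol puts tin mainly on the carbon next to CH2OH and leaves CH3 cis to CH2OH; the minor regioisomer is removed by chromatography.

Step 19
Reactants: 29 (E)-2-(tributylstannyl)but-2-en-1-ol
Product: 30 (E)-tert-butyldimethyl{[2-(tributylstannyl)but-2-en-1-yl]oxy}silane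
Conditions: TBSCl, imidazole, DMF, rt
Reagents that add atoms: tert-butyldimethylsilyl chloride, CC(C)(C)[Si](C)(C)Cl
Why: Standard silylation of a primary allylic alcohol, under which the alkenylstannane is stable.

Step 20
Reactants: 30 (E)-tert-butyldimethyl{[2-(tributylstannyl)but-2-en-1-yl]oxy}silane
Product: 32 (E)-2-[(tert-butyldimethylsilyloxy)methyl]but-2-enoic acid, via alkenyllithium 31 (not isolated)
Conditions: n-BuLi, THF, −78 °C; CO2; 1 M HCl, 0 °C
Reagents that add atoms: carbon dioxide, O=C=O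
Why: Tin–lithium exchange and carboxylation both proceed with retention at the sp2 carbon, so CO2H ends trans to CH3 (the tiglate-type, thermodynamically stable geometry of the target side chain).

Step 21
Reactants: 27 (6R,7R,8S)-6-(tert-butyldimethylsilyloxy)-15-hydroxygermacra-1(10)E,4Z,11(13)-trien-12,8-olide; 32 (E)-2-[(tert-butyldimethylsilyloxy)methyl]but-2-enoic acid
Product: 33 (6R,7R,8S)-6-(tert-butyldimethylsilyloxy)-15-{(E)-2-[(tert-butyldimethylsilyloxy)methyl]but-2-enoyloxy}germacra-1(10)E,4Z,11(13)-trien-12,8-olide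
Conditions: EDC, DMAP (cat.), CH2Cl2, 0 °C to rt
Reagents that add atoms: none
Why: Steglich-type esterification of the only free (primary allylic) hydroxyl; with O6 still silylated no translactonisation to the 6,12-olide can occur.

Step 22
Reactants: 33 (6R,7R,8S)-6-(tert-butyldimethylsilyloxy)-15-{(E)-2-[(tert-butyldimethylsilyloxy)methyl]but-2-enoyloxy}germacra-1(10)E,4Z,11(13)-trien-12,8-olide
Product: 34 target, (6R,7S,8S)-6-hydroxy-15-[(E)-2-(hydroxymethyl)but-2-enoyloxy]germacra-1(10)E,4Z,11(13)-trien-12,8-olide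
Conditions: HF·pyridine, pyridine, THF, 0 °C to rt
Reagents that add atoms: none
Why: Buffered fluoride removes both TBS ethers under non-basic conditions, so neither translactonisation, conjugate addition to the α-methylene lactone nor acid-induced transannular cyclisation should intervene.

Compound list
1 | 4-methoxybenzyl propargyl ether | C#CCOCc1ccc(OC)cc1 | starting material
2 | lithium acetylide of 1 | [Li]C#CCOCc1ccc(OC)cc1 | intermediate
3 | methyl 4-[(4-methoxybenzyl)oxy]but-2-ynoate | COC(=O)C#CCOCc1ccc(OC)cc1 | intermediate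
4 | 4-(tert-butyldimethylsilyloxy)but-1-yne | C#CCCO[Si](C)(C)C(C)(C)C | starting material
5 | (E)-[4-(tert-butyldimethylsilyloxy)-2-methylbut-1-enyl]dimethylalane | C[Al](C)/C=C(\C)CCO[Si](C)(C)C(C)(C)C | intermediate
6 | (E)-6-(tert-butyldimethylsilyloxy)-4-methylhex-3-en-1-ol | OCC/C=C(\C)CCO[Si](C)(C)C(C)(C)C | intermediate
7 | (E)-6-bromo-3-methylhex-3-enyl tert-butyldimethylsilyl ether | BrCC/C=C(\C)CCO[Si](C)(C)C(C)(C)C | intermediate
8 | Grignard reagent of 7 | Br[Mg]CC/C=C(\C)CCO[Si](C)(C)C(C)(C)C | intermediate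
9 | methyl (2Z,6E)-9-(tert-butyldimethylsilyloxy)-3-[(4-methoxybenzyloxy)methyl]-7-methylnona-2,6-dienoate | COC(=O)/C=C(\COCc1ccc(OC)cc1)CC/C=C(\C)CCO[Si](C)(C)C(C)(C)C | intermediate
10 | (2Z,6E)-9-(tert-butyldimethylsilyloxy)-3-[(4-methoxybenzyloxy)methyl]-7-methylnona-2,6-dien-1-ol | OC/C=C(\COCc1ccc(OC)cc1)CC/C=C(\C)CCO[Si](C)(C)C(C)(C)C | intermediate
11 | (2Z,6E)-9-(tert-butyldimethylsilyloxy)-3-[(4-methoxybenzyloxy)methyl]-7-methylnona-2,6-dienal | O=C/C=C(\COCc1ccc(OC)cc1)CC/C=C(\C)CCO[Si](C)(C)C(C)(C)C | intermediate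
12 | tert-butyldimethyl(prop-2-yn-1-yloxy)silane | C#CCO[Si](C)(C)C(C)(C)C | starting material
13 | methylzinc acetylide of 12 | C[Zn]C#CCO[Si](C)(C)C(C)(C)C | intermediate
14 | (4R,5Z,9E)-1,12-bis(tert-butyldimethylsilyloxy)-6-[(4-methoxybenzyloxy)methyl]-10-methyldodeca-5,9-dien-2-yn-4-ol | CC(C)(C)[Si](C)(C)OCC/C(C)=C/CC/C(COCc1ccc(OC)cc1)=C/[C@@H](O)C#CCO[Si](C)(C)C(C)(C)C | intermediate
15 | cyclic sodium alanate (O6–Al–C11 five-membered ring, two 2-methoxyethoxide ligands) | CC(C)(C)[Si](C)(C)OCC/C(C)=C/CC/C(COCc1ccc(OC)cc1)=C/[C@H]2O[Al-](OCCOC)(OCCOC)C(CO[Si](C)(C)C(C)(C)C)=C2.[Na+] | intermediate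
16 | (2Z,4R,5Z,9E)-2-bromo-1,12-bis(tert-butyldimethylsilyloxy)-6-[(4-methoxybenzyloxy)methyl]-10-methyldodeca-2,5,9-trien-4-ol | CC(C)(C)[Si](C)(C)OCC/C(C)=C/CC/C(COCc1ccc(OC)cc1)=C/[C@@H](O)/C=C(\Br)CO[Si](C)(C)C(C)(C)C | intermediate
17 | (2Z,4R,5Z,9E)-2-bromo-1,4,12-tris(tert-butyldimethylsilyloxy)-6-[(4-methoxybenzyloxy)methyl]-10-methyldodeca-2,5,9-triene | CC(C)(C)[Si](C)(C)OCC/C(C)=C/CC/C(COCc1ccc(OC)cc1)=C/[C@@H](O[Si](C)(C)C(C)(C)C)/C=C(\Br)CO[Si](C)(C)C(C)(C)C | intermediate
18 | (2Z,4R,5Z,9E)-2-bromo-4-(tert-butyldimethylsilyloxy)-6-[(4-methoxybenzyloxy)methyl]-10-methyldodeca-2,5,9-triene-1,12-diol | OCC/C(C)=C/CC/C(COCc1ccc(OC)cc1)=C/[C@@H](O[Si](C)(C)C(C)(C)C)/C=C(\Br)CO | intermediate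
19 | (3E,7Z,9R,10Z)-11,12-dibromo-9-(tert-butyldimethylsilyloxy)-7-[(4-methoxybenzyloxy)methyl]-3-methyldodeca-3,7,10-trien-1-ol | OCC/C(C)=C/CC/C(COCc1ccc(OC)cc1)=C/[C@@H](O[Si](C)(C)C(C)(C)C)/C=C(\Br)CBr | intermediate
20 | (3E,7Z,9R,10Z)-11,12-dibromo-9-(tert-butyldimethylsilyloxy)-7-[(4-methoxybenzyloxy)methyl]-3-methyldodeca-3,7,10-trienal | O=CC/C(C)=C/CC/C(COCc1ccc(OC)cc1)=C/[C@@H](O[Si](C)(C)C(C)(C)C)/C=C(\Br)CBr | intermediate
21 | allylchromium(III) dichloride from 20 (Cr on C13) | O=CC/C(C)=C/CC/C(COCc1ccc(OC)cc1)=C/[C@@H](O[Si](C)(C)C(C)(C)C)/C=C(\Br)C[Cr](Cl)Cl | intermediate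
22 | (6R,7R,8S)-11-bromo-6-(tert-butyldimethylsilyloxy)-15-(4-methoxybenzyloxy)-12-norgermacra-1(10)E,4Z,11(13)-trien-8-ol | C=C(Br)[C@@H]1[C@@H](O)C/C(C)=C/CC/C(COCc2ccc(OC)cc2)=C/[C@H]1O[Si](C)(C)C(C)(C)C | intermediate
23 | (6R,7R,8S)-11-(pinacolatoboryl) analogue of 22 | C=C(B1OC(C)(C)C(C)(C)O1)[C@@H]2[C@@H](O)C/C(C)=C/CC/C(COCc3ccc(OC)cc3)=C/[C@H]2O[Si](C)(C)C(C)(C)C | intermediate
24 | (6R,7S,8R)-8β-bromo-11-(pinacolatoboryl)-6-(tert-butyldimethylsilyloxy)-15-(4-methoxybenzyloxy)-12-norgermacra-1(10)E,4Z,11(13)-triene | C=C(B1OC(C)(C)C(C)(C)O1)[C@@H]2[C@H](Br)C/C(C)=C/CC/C(COCc3ccc(OC)cc3)=C/[C@H]2O[Si](C)(C)C(C)(C)C | intermediate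
25 | potassium 8β-bromo-6-(tert-butyldimethylsilyloxy)-15-(4-methoxybenzyloxy)germacra-1(10)E,4Z,11(13)-trien-12-oate | C=C(C(=O)[O-])[C@@H]1[C@H](Br)C/C(C)=C/CC/C(COCc2ccc(OC)cc2)=C/[C@H]1O[Si](C)(C)C(C)(C)C.[K+] | intermediate
26 | (6R,7R,8S)-6-(tert-butyldimethylsilyloxy)-15-(4-methoxybenzyloxy)germacra-1(10)E,4Z,11(13)-trien-12,8-olide | C=C1C(=O)O[C@H]2C/C(C)=C/CC/C(COCc3ccc(OC)cc3)=C/[C@@H](O[Si](C)(C)C(C)(C)C)[C@H]12 | intermediate
27 | (6R,7R,8S)-6-(tert-butyldimethylsilyloxy)-15-hydroxygermacra-1(10)E,4Z,11(13)-trien-12,8-olide | C=C1C(=O)O[C@H]2C/C(C)=C/CC/C(CO)=C/[C@@H](O[Si](C)(C)C(C)(C)C)[C@H]12 | intermediate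
28 | but-2-yn-1-ol | CC#CCO | starting material
29 | (E)-2-(tributylstannyl)but-2-en-1-ol | C/C=C(\CO)[Sn](CCCC)(CCCC)CCCC | intermediate
30 | (E)-tert-butyldimethyl{[2-(tributylstannyl)but-2-en-1-yl]oxy}silane | C/C=C(\CO[Si](C)(C)C(C)(C)C)[Sn](CCCC)(CCCC)CCCC | intermediate
31 | alkenyllithium from 30 | C/C=C(\CO[Si](C)(C)C(C)(C)C)[Li] | intermediate
32 | (E)-2-[(tert-butyldimethylsilyloxy)methyl]but-2-enoic acid | C/C=C(\CO[Si](C)(C)C(C)(C)C)C(=O)O | intermediate
33 | (6R,7R,8S)-6-(tert-butyldimethylsilyloxy)-15-{(E)-2-[(tert-butyldimethylsilyloxy)methyl]but-2-enoyloxy}germacra-1(10)E,4Z,11(13)-trien-12,8-olide | C=C1C(=O)O[C@H]2C/C(C)=C/CC/C(COC(=O)/C(=C/C)CO[Si](C)(C)C(C)(C)C)=C/[C@@H](O[Si](C)(C)C(C)(C)C)[C@H]12 | intermediate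
34 | (6R,7S,8S)-6-hydroxy-15-[(E)-2-(hydroxymethyl)but-2-enoyloxy]germacra-1(10)E,4Z,11(13)-trien-12,8-olide | C=C1C(=O)O[C@H]2C/C(C)=C/CC/C(COC(=O)/C(=C/C)CO)=C/[C@@H](O)[C@H]12 | target

Total step count: 22. Longest linear sequence: 18 (steps 2–17, 21, 22, from 4).

Steps most likely to fail

Step 16 (labelled step). Three processes could defeat it: protodeboronation of the hindered 1,1-disubstituted alkenylboronate before copper takes it over, base-induced loss of HBr towards the 8,9-alkene, or a ring conformation that does not open the backside of C8–Br to the tethered carboxylate. The fallback uses known chemistry, sets out from 22 and comes back at 26. It is a palladium-catalysed carbonylative lactonisation of the bromoalkenyl alcohol (Pd(PPh3)4, CO at 1 atm, Et3N, THF, 60 °C), in which the acylpalladium species is captured by the 8α-hydroxyl with retention at C8. Steps 14 and 15 then fall away and no new compound is made.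

Step 15. Backside attack of external bromide on a ring carbon of the ten-membered ring may be slow, so that elimination to a diene or participation of the C1=C10 π bond (erosion of the inversion) takes over. The fallback avoids any intermolecular substitution on the ring, sets out from 23 and comes back at 26. Dess–Martin oxidation should give the 8-ketone F1. Peripheral hydride delivery (L-Selectride, THF, −78 °C) should push the oxygen into the pseudo-axial position and give the 8β-alcohol F2. MsCl and Et3N should give the 8β-mesylate F3, which is submitted to the conditions of step 16.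

Step 13. Oligomerisation at the dilution needed, β-elimination of bromide or silyloxide from the allylchromium species, or poor facial selectivity relative to C6 may spoil the ring closure. The fallback changes the type of allylmetal and the transition state, sets out from 19 and comes back at 26.
- Bu3SnLi (THF, −78 °C) should convert the allylic bromide into the allylstannane alcohol F4.
- Dess–Martin oxidation should give the stannyl aldehyde F5.
- BF3·OEt2 (CH2Cl2, −78 °C, high dilution) should close the ring through an open transition state, which for γ-substituted allylstannanes is syn-selective and should give the 8β-alcohol F6.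
- Miyaura borylation of F6 leads to the 8β-alcohol F2, and mesylation to the 8β-mesylate F3.
- The conditions of step 16 then give 26, so the inversion of step 15 is no longer needed.

Further compounds
F0 | step 16 | none | none
F1 | step 15 | (6R,7S)-6-(tert-butyldimethylsilyloxy)-15-(4-methoxybenzyloxy)-11-(pinacolatoboryl)-12-norgermacra-1(10)E,4Z,11(13)-trien-8-one | C=C(B1OC(C)(C)C(C)(C)O1)[C@@H]2C(=O)C/C(C)=C/CC/C(COCc3ccc(OC)cc3)=C/[C@H]2O[Si](C)(C)C(C)(C)C
F2 | step 15 | (6R,7R,8R)-6-(tert-butyldimethylsilyloxy)-15-(4-methoxybenzyloxy)-11-(pinacolatoboryl)-12-norgermacra-1(10)E,4Z,11(13)-trien-8-ol (8β-OH) | C=C(B1OC(C)(C)C(C)(C)O1)[C@@H]2[C@H](O)C/C(C)=C/CC/C(COCc3ccc(OC)cc3)=C/[C@H]2O[Si](C)(C)C(C)(C)C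
F3 | step 15 | 8β-methanesulfonate of F2 (6R,7S,8R) | C=C(B1OC(C)(C)C(C)(C)O1)[C@@H]2[C@H](OS(C)(=O)=O)C/C(C)=C/CC/C(COCc3ccc(OC)cc3)=C/[C@H]2O[Si](C)(C)C(C)(C)C
F4 | step 13 | (3E,7Z,9R,10Z)-11-bromo-9-(tert-butyldimethylsilyloxy)-7-[(4-methoxybenzyloxy)methyl]-3-methyl-12-(tributylstannyl)dodeca-3,7,10-trien-1-ol | OCC/C(C)=C/CC/C(COCc1ccc(OC)cc1)=C/[C@@H](O[Si](C)(C)C(C)(C)C)/C=C(\Br)C[Sn](CCCC)(CCCC)CCCC
F5 | step 13 | (3E,7Z,9R,10Z)-11-bromo-9-(tert-butyldimethylsilyloxy)-7-[(4-methoxybenzyloxy)methyl]-3-methyl-12-(tributylstannyl)dodeca-3,7,10-trienal | O=CC/C(C)=C/CC/C(COCc1ccc(OC)cc1)=C/[C@@H](O[Si](C)(C)C(C)(C)C)/C=C(\Br)C[Sn](CCCC)(CCCC)CCCC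
F6 | step 13 | (6R,7R,8R)-11-bromo-6-(tert-butyldimethylsilyloxy)-15-(4-methoxybenzyloxy)-12-norgermacra-1(10)E,4Z,11(13)-trien-8-ol (8β-OH, 8-epimer of 22) | C=C(Br)[C@@H]1[C@H](O)C/C(C)=C/CC/C(COCc2ccc(OC)cc2)=C/[C@H]1O[Si](C)(C)C(C)(C)C
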